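**Assumption:** positions are given in the germacrane numbering of the target (C1–C15, C12 = lactone carbonyl). The carbinol carbon that becomes the C2 ketone and the acetal/lactol carbon are carried as inconsequential epimer mixtures and have no stereodescriptor in the SMILES.

**Retrosynthetic overview**
1. Target ⇐ oxidation of the C2 carbinol and acetylation of the C15 hydroxyl of a ten-membered hydroxy lactone.
2. Key step: the ten-membered carbocycle and the trans-γ-lactone arise together by ring expansion of a five-membered lactol (2,5-dihydrofuran-2-ol); a tethered 2-(bromomethyl)acrylate allylates the anomeric carbon (C6–C7 bond) and the ring oxygen becomes the C15 hydroxyl.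
3. The allylic bromide ⇐ Baylis–Hillman reaction of the C7 aldehyde; the dihydrofuran (which locks the C4=C5 geometry) ⇐ tetronic acid, attached at C3–C4 by nickel cross-electrophile coupling.
4. The C7–C10/C1–C3 chain ⇐ two successive carbonyl allylations of 3-chloro-2-(chloromethyl)prop-1-ene: the first enantioselective (sets C8), the second with chloroacetaldehyde.
5. Ring order: dihydrofuran first (steps 1–2), then the ten-membered ring and the γ-lactone together (step 11).

**Route**

Step 1
Reactants: 1 tetronic acid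
Product: 2 4-bromofuran-2(5H)-one
Conditions: (COBr)2, DMF (cat.), CH2Cl2, 0 → 25 °C
Reagents that add atoms: oxalyl bromide, BrC(=O)C(=O)Br
Why: Vilsmeier-type deoxybromination of the vinylogous acid to the vinylogous acyl bromide, a routine conversion of tetronic acid.

Step 2
Reactants: 2 4-bromofuran-2(5H)-one
Product: 4 4-bromo-2-methoxy-2,5-dihydrofuran, via 4-bromo-2,5-dihydrofuran-2-ol 3 (not isolated)
Conditions: i-Bu2AlH, CH2Cl2, −78 °C; then MeOH, PPTS (cat.), 0 °C
Reagents that add atoms: methanol, CO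
Why: 1,2-reduction of the butenolide to the lactol and Fischer-type acetalisation store the 4-oxy-enal as a ring in which C15–O and C6 are necessarily cis on C4=C5, which fixes the later ring double-bond geometry.

Step 3
Reactants: 5 3-chloro-2-(chloromethyl)prop-1-ene; 6 2-[(tert-butyldimethylsilyl)oxy]acetaldehyde
Product: 8 (2S)-1-[(tert-butyldimethylsilyl)oxy]-4-(chloromethyl)pent-4-en-2-ol, via trimethylsilyl ether 7 (not isolated)
Conditions: CrCl2 (10 mol%), chiral bis(oxazolinyl)carbazole ligand (12 mol%), Mn, Me3SiCl, i-Pr2NEt, THF, 0 °C; then citric acid, MeOH, 0 °C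
Reagents that add atoms: none
Why: catalytic enantioselective Nozaki–Hiyama allylation in which the allylchromium adds through a chair transition state inside the chiral ligand sphere (ligand enantiomer chosen for the S carbinol, which is C8), with 5 in excess so that only one allylic chloride reacts.

Step 4
Reactants: 8 (2S)-1-[(tert-butyldimethylsilyl)oxy]-4-(chloromethyl)pent-4-en-2-ol
Product: 9 (2S)-1-[(tert-butyldimethylsilyl)oxy]-4-(chloromethyl)pent-4-en-2-yl acetate
Conditions: Ac2O, pyridine, DMAP (cat.), CH2Cl2, 0 °C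
Reagents that add atoms: acetic anhydride, CC(=O)OC(C)=O
Why: simple O-acylation installs the C8 acetate of the target early, which also keeps O8 from competing in the later lactonisation.

Step 5
Reactants: 9 (2S)-1-[(tert-butyldimethylsilyl)oxy]-4-(chloromethyl)pent-4-en-2-yl acetate; 10 chloroacetaldehyde
Product: 11 (2S)-1-[(tert-butyldimethylsilyl)oxy]-7-chloro-6-hydroxy-4-methylideneheptan-2-yl acetate
Conditions: In powder, THF/H2O (1:1), 35 °C
Reagents that add atoms: none
Why: aqueous indium Barbier allylation with the second allylic chloride of the isobutenyl linchpin (its two termini are equivalent) forms the C1–C2 bond and the exocyclic methylene; the new carbinol is formed as both epimers, which does not matter because it becomes the ketone.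

Step 6
Reactants: 11 (2S)-1-[(tert-butyldimethylsilyl)oxy]-7-chloro-6-hydroxy-4-methylideneheptan-2-yl acetate
Product: 13 (2S)-1-[(tert-butyldimethylsilyl)oxy]-6-[(tert-butyldiphenylsilyl)oxy]-7-iodo-4-methylideneheptan-2-yl acetate, via silyl ether chloride 12 (not isolated)
Conditions: t-BuPh2SiCl, imidazole, DMF, 25 °C; then NaI, butan-2-one, 80 °C
Reagents that add atoms: tert-butyl(chloro)diphenylsilane, CC(C)(C)[Si](Cl)(c1ccccc1)c1ccccc1; sodium iodide, [Na+].[I-]
Why: silylation of the secondary alcohol followed by Finkelstein exchange turns the primary chloride into the iodide needed for the coupling.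

Step 7
Reactants: 13 (2S)-1-[(tert-butyldimethylsilyl)oxy]-6-[(tert-butyldiphenylsilyl)oxy]-7-iodo-4-methylideneheptan-2-yl acetate; 4 4-bromo-2-methoxy-2,5-dihydrofuran
Product: 14 (2S)-1-[(tert-butyldimethylsilyl)oxy]-6-[(tert-butyldiphenylsilyl)oxy]-7-(5-methoxy-2,5-dihydrofuran-3-yl)-4-methylideneheptan-2-yl acetate
Conditions: NiI2 (10 mol%), 4,4′-di-tert-butyl-2,2′-bipyridine (10 mol%), Mn, DMPU, 40 °C
Reagents that add atoms: none
Why: nickel-catalysed reductive cross-electrophile coupling of a vinyl bromide with a primary alkyl iodide forms C3–C4 at the ring alkene carbon and tolerates acetate, silyl ethers and the acetal.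

Step 8
Reactants: 14 (2S)-1-[(tert-butyldimethylsilyl)oxy]-6-[(tert-butyldiphenylsilyl)oxy]-7-(5-methoxy-2,5-dihydrofuran-3-yl)-4-methylideneheptan-2-yl acetate
Product: 16 (2S)-6-[(tert-butyldiphenylsilyl)oxy]-7-(5-methoxy-2,5-dihydrofuran-3-yl)-4-methylidene-1-oxoheptan-2-yl acetate, via primary alcohol 15 (not isolated)
Conditions: PPTS, MeOH, 25 °C; then Dess–Martin periodinane, NaHCO3, CH2Cl2, 0 °C
Reagents that add atoms: none
Why: selective methanolysis of the primary TBS ether (the secondary TBDPS ether and the methyl acetal persist in methanol) and immediate Dess–Martin oxidation, before any acetyl migration, give the C7 aldehyde.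

Step 9
Reactants: 16 (2S)-6-[(tert-butyldiphenylsilyl)oxy]-7-(5-methoxy-2,5-dihydrofuran-3-yl)-4-methylidene-1-oxoheptan-2-yl acetate; 17 methyl acrylate
Product: 18 methyl (4S)-4-acetoxy-8-[(tert-butyldiphenylsilyl)oxy]-3-hydroxy-9-(5-methoxy-2,5-dihydrofuran-3-yl)-2,6-dimethylidenenonanoate
Conditions: DABCO, methyl acrylate (neat), 25 °C
Reagents that add atoms: none
Why: Morita–Baylis–Hillman reaction of the activated α-acetoxy aldehyde brings in C11–C13; the new carbinol centre is erased in the next step.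

Step 10
Reactants: 18 methyl (4S)-4-acetoxy-8-[(tert-butyldiphenylsilyl)oxy]-3-hydroxy-9-(5-methoxy-2,5-dihydrofuran-3-yl)-2,6-dimethylidenenonanoate
Product: 19 methyl (2Z,4S)-4-acetoxy-2-(bromomethyl)-8-[(tert-butyldiphenylsilyl)oxy]-9-(5-methoxy-2,5-dihydrofuran-3-yl)-6-methylidenenon-2-enoate
Conditions: NBS, Me2S, CH2Cl2, −20 → 0 °C
Reagents that add atoms: N-bromosuccinimide, BrN1C(=O)CCC1=O
Why: Corey–Kim-type activation of the Baylis–Hillman alcohol and SN2′ delivery of bromide give the rearranged Z-2-(bromomethyl)enoate under conditions mild enough for the acetal.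

Step 11
Reactants: 19 methyl (2Z,4S)-4-acetoxy-2-(bromomethyl)-8-[(tert-butyldiphenylsilyl)oxy]-9-(5-methoxy-2,5-dihydrofuran-3-yl)-6-methylidenenon-2-enoate
Product: 22 (4Z,6R,7R,8S)-8-acetoxy-2-[(tert-butyldiphenylsilyl)oxy]-15-hydroxygermacra-4,10(14),11(13)-trien-12,6-olide, via lactol 20 (not isolated), via hydroxy ester 21 (not isolated)
Conditions: PPTS, acetone/H2O (10:1), 0 °C; then CrCl2, THF/DMF (3:1), 2 mM, 25 °C; 0.5 M HCl work-up
Reagents that add atoms: water, O
Why: Proposed new method: a chromium-mediated (Nozaki–Hiyama-type) ring-expanding allylation in which the tethered 2-(methoxycarbonyl)allylchromium generated from the bromide attacks the anomeric carbon of the five-membered lactol through its ring-opened 4-hydroxy-enal tautomer, so that the ring oxygen is exchanged for carbon and the dihydrofuranol is enlarged to the ten-membered carbocycle (ring oxygen released as the C15 hydroxyl), the E-configured allylchromium reacting through a chair transition state anti to the C8 acetate to set C6 (R) and C7 (R) with a trans ring fusion before the alkoxide lactonises; the closest known reaction types are Barbier/Nozaki–Hiyama allylations of lactols (intermolecular) and intramolecular Nozaki–Hiyama allylations of aldehydes that close germacranolide rings.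

Step 12
Reactants: 22 (4Z,6R,7R,8S)-8-acetoxy-2-[(tert-butyldiphenylsilyl)oxy]-15-hydroxygermacra-4,10(14),11(13)-trien-12,6-olide
Product: 23 (4Z,6R,7R,8S)-8,15-diacetoxy-2-[(tert-butyldiphenylsilyl)oxy]germacra-4,10(14),11(13)-trien-12,6-olide
Conditions: Ac2O, pyridine, CH2Cl2, 0 °C
Reagents that add atoms: acetic anhydride, CC(=O)OC(C)=O
Why: acetylation of the only free hydroxyl, the primary allylic one at C15.

Step 13
Reactants: 23 (4Z,6R,7R,8S)-8,15-diacetoxy-2-[(tert-butyldiphenylsilyl)oxy]germacra-4,10(14),11(13)-trien-12,6-olide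
Product: 25 (4Z,6R,7R,8S)-8,15-diacetoxy-2-oxogermacra-4,10(14),11(13)-trien-12,6-olide, via C2 alcohol 24 (not isolated)
Conditions: HF·pyridine, THF, 25 °C; then Dess–Martin periodinane, NaHCO3, CH2Cl2, 0 °C
Reagents that add atoms: none
Why: fluoride desilylation and buffered Dess–Martin oxidation give the ketone without acid or base that would move the two β,γ-double bonds into conjugation, and both epimers at C2 converge on the target.

**Compound list**

1 | tetronic acid (4-hydroxyfuran-2(5H)-one) | OC1=CC(=O)OC1 | starting material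
2 | 4-bromofuran-2(5H)-one | BrC1=CC(=O)OC1 | intermediate
3 | 4-bromo-2,5-dihydrofuran-2-ol (lactol) | OC1OCC(Br)=C1 | intermediate
4 | 4-bromo-2-methoxy-2,5-dihydrofuran (racemic) | COC1OCC(Br)=C1 | intermediate
5 | 3-chloro-2-(chloromethyl)prop-1-ene | C=C(CCl)CCl | starting material
6 | 2-[(tert-butyldimethylsilyl)oxy]acetaldehyde (silyl-protected glycolaldehyde) | O=CCO[Si](C)(C)C(C)(C)C | starting material
7 | O-trimethylsilyl ether of 8, (2S) | CC(C)(C)[Si](C)(C)OC[C@@H](O[Si](C)(C)C)CC(=C)CCl | intermediate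
8 | (2S)-1-[(tert-butyldimethylsilyl)oxy]-4-(chloromethyl)pent-4-en-2-ol | CC(C)(C)[Si](C)(C)OC[C@@H](O)CC(=C)CCl | intermediate
9 | (2S)-1-[(tert-butyldimethylsilyl)oxy]-4-(chloromethyl)pent-4-en-2-yl acetate | CC(C)(C)[Si](C)(C)OC[C@@H](OC(C)=O)CC(=C)CCl | intermediate
10 | chloroacetaldehyde | O=CCCl | starting material
11 | (2S)-1-[(tert-butyldimethylsilyl)oxy]-7-chloro-6-hydroxy-4-methylideneheptan-2-yl acetate (C6 epimers) | CC(C)(C)[Si](C)(C)OC[C@@H](OC(C)=O)CC(=C)CC(O)CCl | intermediate
12 | (2S)-1-[(tert-butyldimethylsilyl)oxy]-6-[(tert-butyldiphenylsilyl)oxy]-7-chloro-4-methylideneheptan-2-yl acetate | CC(C)(C)[Si](C)(C)OC[C@@H](OC(C)=O)CC(=C)CC(CCl)O[Si](c1ccccc1)(c1ccccc1)C(C)(C)C | intermediate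
13 | (2S)-1-[(tert-butyldimethylsilyl)oxy]-6-[(tert-butyldiphenylsilyl)oxy]-7-iodo-4-methylideneheptan-2-yl acetate | CC(C)(C)[Si](C)(C)OC[C@@H](OC(C)=O)CC(=C)CC(CI)O[Si](c1ccccc1)(c1ccccc1)C(C)(C)C | intermediate
14 | (2S)-1-[(tert-butyldimethylsilyl)oxy]-6-[(tert-butyldiphenylsilyl)oxy]-7-(5-methoxy-2,5-dihydrofuran-3-yl)-4-methylideneheptan-2-yl acetate | CC(C)(C)[Si](C)(C)OC[C@@H](OC(C)=O)CC(=C)CC(CC1=CC(OC)OC1)O[Si](c1ccccc1)(c1ccccc1)C(C)(C)C | intermediate
15 | (2S)-6-[(tert-butyldiphenylsilyl)oxy]-1-hydroxy-7-(5-methoxy-2,5-dihydrofuran-3-yl)-4-methylideneheptan-2-yl acetate | OC[C@@H](OC(C)=O)CC(=C)CC(CC1=CC(OC)OC1)O[Si](c1ccccc1)(c1ccccc1)C(C)(C)C | intermediate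
16 | (2S)-6-[(tert-butyldiphenylsilyl)oxy]-7-(5-methoxy-2,5-dihydrofuran-3-yl)-4-methylidene-1-oxoheptan-2-yl acetate | O=C[C@@H](OC(C)=O)CC(=C)CC(CC1=CC(OC)OC1)O[Si](c1ccccc1)(c1ccccc1)C(C)(C)C | intermediate
17 | methyl acrylate | C=CC(=O)OC | starting material
18 | methyl (4S)-4-acetoxy-8-[(tert-butyldiphenylsilyl)oxy]-3-hydroxy-9-(5-methoxy-2,5-dihydrofuran-3-yl)-2,6-dimethylidenenonanoate (C3 epimers) | COC(=O)C(=C)C(O)[C@@H](OC(C)=O)CC(=C)CC(CC1=CC(OC)OC1)O[Si](c1ccccc1)(c1ccccc1)C(C)(C)C | intermediate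
19 | methyl (2Z,4S)-4-acetoxy-2-(bromomethyl)-8-[(tert-butyldiphenylsilyl)oxy]-9-(5-methoxy-2,5-dihydrofuran-3-yl)-6-methylidenenon-2-enoate | COC(=O)/C(CBr)=C/[C@@H](OC(C)=O)CC(=C)CC(CC1=CC(OC)OC1)O[Si](c1ccccc1)(c1ccccc1)C(C)(C)C | intermediate
20 | methyl (2Z,4S)-4-acetoxy-2-(bromomethyl)-8-[(tert-butyldiphenylsilyl)oxy]-9-(5-hydroxy-2,5-dihydrofuran-3-yl)-6-methylidenenon-2-enoate (lactol) | COC(=O)/C(CBr)=C/[C@@H](OC(C)=O)CC(=C)CC(CC1=CC(O)OC1)O[Si](c1ccccc1)(c1ccccc1)C(C)(C)C | intermediate
21 | ring-closed hydroxy ester: methyl (4Z)-8-acetoxy-2-[(tert-butyldiphenylsilyl)oxy]-6,15-dihydroxygermacra-4,10(14),11(13)-trien-12-oate, with C6, C7 and C8 arranged in space as in 22 | C=C1CC(O[Si](c2ccccc2)(c2ccccc2)C(C)(C)C)C/C(CO)=C/[C@@H](O)[C@H](C(=C)C(=O)OC)[C@@H](OC(C)=O)C1 | intermediate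
22 | (4Z,6R,7R,8S)-8-acetoxy-2-[(tert-butyldiphenylsilyl)oxy]-15-hydroxygermacra-4,10(14),11(13)-trien-12,6-olide (C3 and C6 trans across C4=C5; C2 epimers) | C=C1CC(O[Si](c3ccccc3)(c3ccccc3)C(C)(C)C)C/C(CO)=C/[C@H]2OC(=O)C(=C)[C@@H]2[C@@H](OC(C)=O)C1 | intermediate
23 | (4Z,6R,7R,8S)-8,15-diacetoxy-2-[(tert-butyldiphenylsilyl)oxy]germacra-4,10(14),11(13)-trien-12,6-olide | C=C1CC(O[Si](c3ccccc3)(c3ccccc3)C(C)(C)C)C/C(COC(C)=O)=C/[C@H]2OC(=O)C(=C)[C@@H]2[C@@H](OC(C)=O)C1 | intermediate
24 | (4Z,6R,7R,8S)-8,15-diacetoxy-2-hydroxygermacra-4,10(14),11(13)-trien-12,6-olide | C=C1CC(O)C/C(COC(C)=O)=C/[C@H]2OC(=O)C(=C)[C@@H]2[C@@H](OC(C)=O)C1 | intermediate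
25 | (4Z,6R,7R,8S)-8,15-diacetoxy-2-oxogermacra-4,10(14),11(13)-trien-12,6-olide (CNP0183179.1) | C=C1CC(=O)C/C(COC(C)=O)=C/[C@H]2OC(=O)C(=C)[C@@H]2[C@@H](OC(C)=O)C1 | target

**Step count**
Total: 13 steps. Longest linear sequence: 11 steps (steps 3–13, from 5 and 6); the dihydrofuran branch (steps 1–2) joins at step 7.

**Steps most likely to fail**

Step 11 (the proposed new ring-expanding allylation). Risks: the lactol 20 can lose water to a furan, its open-chain form is a minor tautomer, and the facial selectivity in the macrocyclic transition state is untested. The fallback uses known chemistry, a conventional intramolecular Nozaki–Hiyama allylation of an open-chain enal whose O15 is already acetylated. It sets out from 2 and 13 and comes back to the route at 23. Compound 2 is reduced fully with i-Bu2AlH (3 equiv) to (E)-2-bromobut-2-ene-1,4-diol F1 (the two hydroxymethyl groups cis). The less hindered hydroxyl, remote from bromine, is silylated with TBSCl to give the mono-silyl ether F2, and the other hydroxyl is acetylated to give the acetate F3. F3 is coupled with 13 under the conditions of step 7 to the open-chain coupling product F4. Methanolysis of both primary TBS ethers (PPTS, MeOH) gives the diol F5, which Dess–Martin periodinane oxidises to the dialdehyde F6. The Baylis–Hillman reaction with methyl acrylate takes place only at the saturated α-acetoxy aldehyde and gives F7, and NBS/Me2S gives the allylic bromide F8. CrCl2 in THF/DMF at high dilution closes the ten-membered ring onto the enal to give the hydroxy ester F9, which lactonises on acidic work-up to 23.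

Step 9 (Baylis–Hillman reaction). Risks: the reaction is slow, and the amine can epimerise C8 of the α-acetoxy aldehyde or cause acetyl migration. The fallback replaces amine catalysis by addition of a preformed vinylaluminium reagent. It sets out from 16 and comes back at 18. Methyl propiolate is treated with i-Bu2AlH and HMPA in THF at 0 °C to give methyl 2-(diisobutylalumanyl)prop-2-enoate F10, which adds to 16 at −78 °C without base and gives 18 directly.

Step 7 (nickel cross-electrophile coupling). Risks: β-elimination of the silyloxy group from the alkyl intermediate, homocoupling, or loss of the allylic acetal. The fallback is a polar Negishi coupling with a preformed organozinc. It sets out from 13 and comes back at 14. Zinc insertion into 13 (Zn dust, LiCl, THF, 40 °C) gives the alkylzinc iodide F11, which is coupled with 4 using Pd(OAc)2 and SPhos in THF at 25 °C to give 14.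

**Further compounds**

F1 | step 11 | (E)-2-bromobut-2-ene-1,4-diol (hydroxymethyl groups cis) | OC/C(Br)=C\CO
F2 | step 11 | (E)-2-bromo-4-[(tert-butyldimethylsilyl)oxy]but-2-en-1-ol | OC/C(Br)=C\CO[Si](C)(C)C(C)(C)C
F3 | step 11 | (E)-2-bromo-4-[(tert-butyldimethylsilyl)oxy]but-2-en-1-yl acetate | CC(=O)OC/C(Br)=C\CO[Si](C)(C)C(C)(C)C
F4 | step 11 | (2S,8Z)-8-(acetoxymethyl)-1,10-bis[(tert-butyldimethylsilyl)oxy]-6-[(tert-butyldiphenylsilyl)oxy]-4-methylidenedec-8-en-2-yl acetate | CC(C)(C)[Si](C)(C)OC[C@@H](OC(C)=O)CC(=C)CC(C/C(COC(C)=O)=C/CO[Si](C)(C)C(C)(C)C)O[Si](c1ccccc1)(c1ccccc1)C(C)(C)C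
F5 | step 11 | (2S,8Z)-8-(acetoxymethyl)-6-[(tert-butyldiphenylsilyl)oxy]-1,10-dihydroxy-4-methylidenedec-8-en-2-yl acetate | OC[C@@H](OC(C)=O)CC(=C)CC(C/C(COC(C)=O)=C/CO)O[Si](c1ccccc1)(c1ccccc1)C(C)(C)C
F6 | step 11 | (2S,8Z)-8-(acetoxymethyl)-6-[(tert-butyldiphenylsilyl)oxy]-4-methylidene-1,10-dioxodec-8-en-2-yl acetate | O=C[C@@H](OC(C)=O)CC(=C)CC(C/C(COC(C)=O)=C/C=O)O[Si](c1ccccc1)(c1ccccc1)C(C)(C)C
F7 | step 11 | methyl (4S,10Z)-4-acetoxy-10-(acetoxymethyl)-8-[(tert-butyldiphenylsilyl)oxy]-3-hydroxy-2,6-dimethylidene-12-oxododec-10-enoate | COC(=O)C(=C)C(O)[C@@H](OC(C)=O)CC(=C)CC(C/C(COC(C)=O)=C/C=O)O[Si](c1ccccc1)(c1ccccc1)C(C)(C)C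
F8 | step 11 | methyl (2Z,4S,10Z)-4-acetoxy-10-(acetoxymethyl)-2-(bromomethyl)-8-[(tert-butyldiphenylsilyl)oxy]-6-methylidene-12-oxododeca-2,10-dienoate | COC(=O)/C(CBr)=C/[C@@H](OC(C)=O)CC(=C)CC(C/C(COC(C)=O)=C/C=O)O[Si](c1ccccc1)(c1ccccc1)C(C)(C)C
F9 | step 11 | 15-O-acetyl derivative of 21 (ring-closed hydroxy ester) | C=C1CC(O[Si](c2ccccc2)(c2ccccc2)C(C)(C)C)C/C(COC(C)=O)=C/[C@@H](O)[C@H](C(=C)C(=O)OC)[C@@H](OC(C)=O)C1
F10 | step 9 | methyl 2-(diisobutylalumanyl)prop-2-enoate | COC(=O)C(=C)[Al](CC(C)C)CC(C)C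
F11 | step 7 | alkylzinc iodide from 13: {(6S)-6-acetoxy-7-[(tert-butyldimethylsilyl)oxy]-2-[(tert-butyldiphenylsilyl)oxy]-4-methylideneheptyl}zinc iodide | CC(C)(C)[Si](C)(C)OC[C@@H](OC(C)=O)CC(=C)CC(C[Zn]I)O[Si](c1ccccc1)(c1ccccc1)C(C)(C)C
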